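Early on, the question is how little isomer of the product stands beside the target; later, how much has joined it. So I follow one molecule and ask its chance per hour of being found as isomer.

| flask | starting material | reagent | remark | time |
|---|---|---|---|---|
| Tuesday's | 0.50 M | 2 equiv | run made earlier |  |
| Friday's | 0.75 M | 2 equiv | run made earlier |  |
| Wednesday's | 1 M | 3 equiv | run made earlier |  |
| flask | 1.0 M | 2.00 equiv |  | 15 h |

| run | time / h | target / % | isomer of the product / % |
|---|---|---|---|
| Tuesday's | 2.50 | 49.6 | 1.1 |
| Tuesday's | 5.00 | 54.7 | 2.2 |
| Tuesday's | 6.00 | 56.2 | 3.8 |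
| Tuesday's | 10.0 | 54.6 | 6.5 |
| Friday's | 1.00 | 33.4 | 1.4 |
| Friday's | 3.00 | 54.7 | 1.6 |
| Friday's | 6.00 | 55.8 | 2.9 |
| Friday's | 10.0 | 54.6 | 6.1 |
| Wednesday's | 1.00 | 43.9 | 0.6 |
| Wednesday's | 3.00 | 57.6 | 2.5 |
| Wednesday's | 6.00 | 56.1 | 3.5 |
| Wednesday's | 10.0 | 55.0 | 6.0 |

(each reading ± 0.5 percentage points)

- share of target in target plus isomer of the product at 8.0 min
- share of target in target plus isomer of the product at 15 h
- which of target and isomer of the product there is more of at 15 h

- the earlier runs were read with a standard deviation of 0.5 percentage points

At 10.0 h the three runs read 6.5%, 6.1% and 6.0% isomer, within 0.5 points of each other across the charges, so I pool them. Isomer over target, divided by that time, is 0.0113 h⁻¹. This is the leak λ: the chance per hour that a molecule counted as target turns up as isomer. For the flask I take isomer over target as λ times time, so I reckon the target's share at 15 h at 85.5%, with target ahead. At 8.0 min the same line gives 99.8%, but the readings of Friday's and Wednesday's runs at 1.00 h, pooled, lie above the line and read a share of 97.5% at that later time, so for the flask at 8.0 min I expect a value between these two.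

The forecast, reading “slow first-order isomerisation of the target”, says 98%, 84.5% and target. The flask gives 98.9%, 85.2% and target, with 53.1% target against 9.25% isomer.

    starting material + reagent → intermediate + released group (k = 3.62 × 10⁻⁴ L mol⁻¹ s⁻¹)
    intermediate ⇌ target (K = 1.40, k = 4.13 × 10⁻⁴ s⁻¹)
    intermediate ⇌ isomer of the product (K = 7.01, k = 4.40 × 10⁻⁶ s⁻¹)
    crystals ⇌ released group, rate k4*(cs4 - [released group]) while solid is left; crystals form when [released group] > cs4 (solubility = 0.0540 M, k = 0.0110 s⁻¹)

In the scheme the isomer comes from the intermediate, of which the flask holds 37.7% at 15 h. The neighbour flask, charged with 0.500 equiv of reagent, has 0% of this limiting reagent left and holds 50.0% starting material and 26.6% target at 15 h. λ times time times that target gives 4.51% isomer, and that neighbour flask holds 4.47%.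

The earlier runs and the new flask are simulated on assumed constants; the scatter is artificial.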